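(The earlier runs and the new flask are simulated on assumed constants.)

If each starting material takes up two partner on its way to target, then a count of the charges, in which no time appears, tells what share of the starting material partner can carry to target in a finished flask, and that count can choose the next run. Dividing the partner charge by two, and then by the starting-material charge, gives 100% for the recipe below. This is the partner ceiling: the share of the charge that partner can carry to the end, which is what a limiting reagent allows. The two is our supposition, not a reading.

| flask | starting material | partner | temperature | remark | time |
|---|---|---|---|---|---|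
| east | 0.54 M | 1.6 M | 20 °C | run made earlier |  |
| west | 1.2 M | 1.6 M | 50 °C | run made earlier |  |
| north-west | 0.80 M | 2.4 M | 20 °C | run made earlier |  |
| autumn | 0.80 M | 1.60 M | 75 °C |  | 1.0 h |
| summer | 0.80 M | 1.60 M | 25 °C |  | 1.0 h |
| noon | 0.80 M | 1.60 M | 50 °C |  | 1.0 h |

| run | time / h | target / % | starting material / % |
|---|---|---|---|
| east | 1.50 | 22.2 | 25.6 |
| east | 4.00 | 50.3 | 1.4 |
| east | 8.00 | 56.8 | 0 |
| east | 12.0 | 55.7 | 1.2 |
| west | 0.333 | 42.5 | 1.6 |
| west | 0.833 | 42.2 | 0 |
| west | 1.50 | 45.3 | 0.5 |
| west | 3.00 | 42.9 | 0.5 |
| north-west | 1.50 | 22.3 | 23.8 |
| north-west | 4.00 | 50.6 | 4.3 |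
| north-west | 8.00 | 56.0 | 1.1 |
| north-west | 12.0 | 57.6 | 0 |

(scatter of a reading: 1 percentage point)



1. the flask with the highest amount of target, in percent of the starting material charged ("all alike" if they lie within 1.5 percentage points) (autumn / summer / noon / all alike)
2. final target, as a percentage of the starting material charged, in autumn
3. final target, as a percentage of the starting material charged, in summer
4. final target, as a percentage of the starting material charged, in noon

The east and north-west runs hold more partner than that need, and their late readings level at about 56.5% at the colder temperature. The west run has a ceiling of 66.7% and its readings level at about 43.2%, which is 64.8% of that ceiling, more than the 56.5% kept by the cold runs. Read this way, the low west plateau belongs to its charge, and the warmer flask keeps the larger share. We would therefore leave the recipe's charge as it stands and choose by temperature: we put noon near 64.8%, the west share times the ceiling, and autumn, being hotter, above it. Summer we leave out of the decision, since the colder east run still showed 25.6% starting material at 1.50 h.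

The forecast differs from us: it puts noon first at 48%, with autumn at 43%, “if heat erodes selectivity”, and summer at 24%.

The flasks give 82.4% in autumn, 72.3% at noon and 27.9% in summer, so autumn holds most.

    starting material → intermediate A (k = 4.81 × 10⁻⁴ /s, Ea = 98.0 kJ/mol)
    partner + intermediate A → intermediate B (k = 0.00143 /M/s, Ea = 57.0 kJ/mol)
    intermediate B ⇌ intermediate C (K = 2.09, k = 5.59 × 10⁻⁴ /s, Ea = 85.0 kJ/mol, ΔH = −28.0 kJ/mol)
    partner + intermediate C → target (k = 0.0170 /M/s, Ea = 59.0 kJ/mol)
    target ⇌ isomer of the product (K = 0.660, k = 0.00139 /s, Ea = 92.0 kJ/mol, ΔH = −20.0 kJ/mol)
    (constants at 25 °C)

In autumn the slowest mode of the whole flask, as it stands at the asked time, has a half-life of 0.354 h, about a third of the 1.0 h allowed, and partner is down to 0.44% of its own charge, with 82.4% target and 17.1% isomer of the product standing together near the ceiling of 100%. The neighbour of autumn with 1.14 equiv of partner has a ceiling of 57.1%, and it ends with 0% of its partner left and 39.2% target.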